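**The question.** How much of the charge sits in the leading species after 4.0 min and after 8.0 min at 0.23 M? First ask where the material can be: not yet at intermediate C, in it, or past it.

| flask | substrate | remark | time |
|---|---|---|---|
| elm | 0.12 M | run made earlier |  |
| cedar | 0.46 M | run made earlier |  |
| Saturday's | 0.23 M |  | 4.0 min |
| Thursday's | 0.23 M |  | 8.0 min |

| run | time / min | product / % | intermediate C / % | intermediate A / % | substrate / % | intermediate B / % | intermediate D / % |
|---|---|---|---|---|---|---|---|
| elm | 0.333 | 0.4 | 0.9 | 37.4 | 56.5 | 5.2 | 0.3 |
| elm | 1.00 | 0.4 | 11.7 | 33.5 | 43.1 | 11.5 | 0.3 |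
| elm | 2.00 | 0 | 31.4 | 23.8 | 31.6 | 11.1 | 1.2 |
| elm | 3.00 | 0.2 | 47.4 | 16.7 | 23.3 | 9.0 | 0.4 |
| elm | 4.00 | 0 | 59.4 | 12.4 | 16.4 | 6.7 | 2.5 |
| cedar | 0.833 | 0 | 8.5 | 34.9 | 45.4 | 11.4 | 0 |
| cedar | 1.50 | 0.2 | 21.6 | 28.0 | 37.0 | 11.6 | 0.5 |
| cedar | 2.50 | 1.0 | 39.5 | 21.2 | 27.2 | 10.8 | 1.1 |
| cedar | 3.00 | 0.2 | 47.2 | 18.0 | 22.7 | 9.0 | 1.4 |
| cedar | 4.00 | 0.7 | 59.4 | 13.5 | 16.2 | 7.0 | 2.4 |

(readings scatter by 0.5 percentage points)

- a reading or a percentage of product counts all its forms, free or not
- a reading of substrate is of its free form alone

1. which of these there is most of at the end, counted by the substrate in it, Saturday's (intermediate D / substrate / intermediate C / intermediate A / intermediate B)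
2. which of these there is most of at the end, counted by the substrate in it, Thursday's (intermediate D / substrate / intermediate C / intermediate A / intermediate B)
3. how much there is at the end of the one of these that leads, in percent of the substrate charged: Saturday's
4. how much there is at the end of the one of these that leads, in percent of the substrate charged: Thursday's

**Charge aside.** At 4.00 min, the elm and cedar runs read intermediate C at 59.4% and 59.4%, though their charges differ 3.83-fold. So I treat the percentages as first-order behaviour and carry them to both new flasks. At that reading of the elm run, intermediate C leads, so for Saturday's I commit to intermediate C near 59.4%.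

**Upstream stock.** Call substrate, intermediate A and intermediate B the upstream stock. The elm run's c(substrate) from 2.00 min to 4.00 min reads 0.328 min⁻¹. This is the drain rate, the fall of ln c(substrate) per minute, and I let the stock follow it. The elm stock of 35.5% at 4.00 min becomes 9.56% for Thursday's flask.

**My bracket.** Removing that stock and the elm run's 2.50% of intermediate D plus product at 4.00 min leaves a reckoned ceiling of 87.9%. That sum rose 1.9 percentage points in the elm run's last minute. Holding this pace gives an estimated upper edge of 80.3%. Scaling the pace with intermediate C, taken at the ceiling, gives an estimated lower edge of 76.7%. Scatter can move either edge by about 4 points.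

**The forecast.** It names intermediate C for Saturday's at 59.6% (58.4% to 60.8%), and intermediate C for Thursday's at 79% (73% to 83%), on the ground that the kinetics are “effectively first order and percentages carry over”. Its Thursday value lies inside my bracket.

**The flasks.** Saturday's gives intermediate C at 59.6%. Thursday's gives intermediate C at 77.1%, just above my lower edge.

    substrate ⇌ intermediate A (K = 0.850, k = 0.0570 s⁻¹)
    intermediate A → intermediate B (k = 0.0120 s⁻¹)
    intermediate B → intermediate C (k = 0.0280 s⁻¹)
    intermediate C ⇌ intermediate D (K = 0.370, k = 5.90 × 10⁻⁴ s⁻¹)
    intermediate D → intermediate E (k = 0.00530 s⁻¹)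
    intermediate E ⇌ product (K = 0.430, k = 0.220 s⁻¹)
    substrate + product ⇌ idle adduct, settled at all times (K = 11.0 L mol⁻¹)

**Drain rate again.** Thursday's upstream stock is 10.3%, against my 9.56%. Now take Saturday's flask read at 2.5 min. At the drain rate, I reckon the elm stock at 2.00 min down to 56.4%. Removing that and the elm run's 1.20% of intermediate D plus product at 2.00 min leaves 42.4%. That flask holds 40.5% of intermediate C.

All runs were generated by integration for an exercise; the scatter is artificial.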